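**Retrosynthetic overview**

1. The target comes from 1-(3,5-dimethoxyphenyl)tricosan-2-one by cleavage of the two methyl ethers.
2. That ketone is cut at C3'–C4' (side chain counted from the ring). C3' is the diazo carbon of ArCH2C(=O)CHN2 and C4' is the boron-bearing carbon of dichloro(icosyl)borane. Two donor carbons are joined by a 1,2-shift from boron to carbon with loss of N2 (Hooz reaction), and the ketone appears through a boron enolate.
3. The diazo ketone comes from 3,5-dimethoxyphenylacetic acid and diazomethane; the borane comes from icos-1-ene, BCl3 and Et3SiH.
4. Enabling feature: C3' is an unbranched CH2 directly beside the C2' carbonyl, so it can be carried as a diazomethyl carbon. C4' is the primary end of an unbranched C20 chain, which is where boron sits after anti-Markovnikov hydroboration of a terminal alkene.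
5. No ring is formed. The benzene ring is bought with its 1,3,5-pattern and is insulated from the chemistry by C1'H2.

Key step: step 3

Remark: compounds 1 and 4 are taken as commercial. Diazomethane is used as a dried ethereal solution prepared from N-methyl-N-nitroso-p-toluenesulfonamide. The geometry of enolate 8 is of no consequence and is left undefined.

**Step 1**
Reactants: 1 (3,5-dimethoxyphenyl)acetic acid
Product: 3 1-diazo-3-(3,5-dimethoxyphenyl)propan-2-one, via (3,5-dimethoxyphenyl)acetyl chloride 2 (not isolated)
Conditions: (COCl)2, cat. DMF, CH2Cl2, 0 °C → rt; evaporate; then add to CH2N2 (3 equiv), Et2O, 0 °C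
Reagents that add atoms: diazomethane, C=[N+]=[N-]
Why: This is the acylation of diazomethane by an acid chloride (first stage of the Arndt–Eistert sequence); inverse addition into excess CH2N2 lets a second equivalent take up the HCl, so no amine base is present that could turn the arylacetyl chloride into a ketene.

**Step 2**
Reactants: 4 icos-1-ene
Product: 5 dichloro(icosyl)borane
Conditions: BCl3 (1.0 equiv, 1 M in hexanes), hexane, −78 °C; then Et3SiH (1.0 equiv), −78 °C → rt; volatiles removed in vacuo, residue taken up in Et2O under Ar and used at once
Reagents that add atoms: boron trichloride, ClB(Cl)Cl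
Why: This is hydroboration with dichloroborane generated in situ from BCl3 and a trialkylsilane; the B–H bond adds to the unhindered terminal alkene with boron on the terminal carbon, and the reaction stops at the monoalkyl stage because the product has no B–H left.

**Step 3**
Reactants: 3 1-diazo-3-(3,5-dimethoxyphenyl)propan-2-one; 5 dichloro(icosyl)borane
Product: 9 1-(3,5-dimethoxyphenyl)tricosan-2-one, via borate-diazonium adduct 6 (not isolated), via C-boryl ketone 7 (not isolated), via boron enolate 8 (not isolated)
Conditions: 5 (1.1 equiv) added to 3, Et2O, −78 °C → −25 °C (N2 evolution); then H2O, −25 °C → rt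
Reagents that add atoms: none
Why: This is a Hooz reaction (alkylation of an α-diazo ketone by an organoborane): the nucleophilic diazo carbon C3' of 3 adds to the electron-poor boron of 5 to give borate 6, in which the icosyl carbon C4' shifts from boron to C3' as N2 leaves, so C3' acts first as donor and then as acceptor while C4' is a donor throughout; the C-boryl ketone 7 then moves boron to oxygen and enolate 8 is protonated at C3' by water. The closest known reaction type is the alkylation of diazoacetone, diazoacetophenone and ethyl diazoacetate by trialkylboranes and alkyldichloroboranes made from terminal alkenes. No ring is closed and no stereocentre survives, because the transient stereocentre at C3' in 6 and 7 is erased in 8 and C3' ends as a CH2 group. The step needs site selectivity for C3' over the more acidic benzylic C1', which is secured because the new bond can only form at the carbon that carries N2 and no base or free enolate is present. It also needs a single alkylation, which is secured because 8 has no leaving group left and 5 carries only one carbon group that can migrate. Chloride migration and attack of the electron-rich ring on C3' are the competing paths, and they should be held back by the low temperature and the ready migration of a primary alkyl group on four-coordinate boron.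

**Step 4**
Reactants: 9 1-(3,5-dimethoxyphenyl)tricosan-2-one
Product: 11 5-(2-oxotricosyl)benzene-1,3-diol (5-(2'-oxotricosyl)resorcinol), via bis(dibromoboryl) ether 10 (not isolated)
Conditions: BBr3 (4 equiv), CH2Cl2, −78 °C → rt; then ice/H2O
Reagents that add atoms: none
Why: This is Lewis-acid cleavage of aryl methyl ethers with BBr3 (bromide attacks the methyl group of the boron-complexed ether); the saturated ketone only binds one equivalent of the reagent reversibly, and the aryl borate is hydrolysed on work-up.

**Compound list**

1 | (3,5-dimethoxyphenyl)acetic acid | COc1cc(CC(=O)O)cc(OC)c1 | starting material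
2 | (3,5-dimethoxyphenyl)acetyl chloride | COc1cc(CC(=O)Cl)cc(OC)c1 | intermediate
3 | 1-diazo-3-(3,5-dimethoxyphenyl)propan-2-one | COc1cc(CC(=O)C=[N+]=[N-])cc(OC)c1 | intermediate
4 | icos-1-ene | CCCCCCCCCCCCCCCCCCC=C | starting material
5 | dichloro(icosyl)borane | CCCCCCCCCCCCCCCCCCCCB(Cl)Cl | intermediate
6 | dichloro[1-diazonio-3-(3,5-dimethoxyphenyl)-2-oxopropyl](icosyl)borate, zwitterion, racemic | CCCCCCCCCCCCCCCCCCCC[B-](Cl)(Cl)C([N+]#N)C(=O)Cc1cc(OC)cc(OC)c1 | intermediate
7 | 3-(dichloroboranyl)-1-(3,5-dimethoxyphenyl)tricosan-2-one, racemic | CCCCCCCCCCCCCCCCCCCCC(B(Cl)Cl)C(=O)Cc1cc(OC)cc(OC)c1 | intermediate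
8 | dichloro{[1-(3,5-dimethoxyphenyl)tricos-2-en-2-yl]oxy}borane, E/Z undefined | CCCCCCCCCCCCCCCCCCCCC=C(OB(Cl)Cl)Cc1cc(OC)cc(OC)c1 | intermediate
9 | 1-(3,5-dimethoxyphenyl)tricosan-2-one | CCCCCCCCCCCCCCCCCCCCCC(=O)Cc1cc(OC)cc(OC)c1 | intermediate
10 | 1-[3,5-bis(dibromoboranyloxy)phenyl]tricosan-2-one | CCCCCCCCCCCCCCCCCCCCCC(=O)Cc1cc(OB(Br)Br)cc(OB(Br)Br)c1 | intermediate
11 | 5-(2-oxotricosyl)benzene-1,3-diol | CCCCCCCCCCCCCCCCCCCCCC(=O)Cc1cc(O)cc(O)c1 | target

**Step count**

Total steps: 4. Longest linear sequence: 3 (steps 1, 3, 4; step 2 is the one-step side branch).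

**Steps most likely to fail**

Step 3. The Lewis-acidic borane, or traces of HCl in it, may convert the diazo carbon into a diazonium centre that is captured before the alkyl shift. Capture could be by the electron-rich C2/C6 of the dimethoxyphenyl ring (five-membered ring closure) or by chloride; chloride could also migrate in place of the alkyl group. The fallback sets out from 1 and comes back at 9, making the same C3'–C4' bond with normal polarity by an acetoacetic ester alkylation. Chloride 2, made from 1 as in step 1, would acylate Meldrum's acid (pyridine, CH2Cl2, 0 °C) to give 5-[2-(3,5-dimethoxyphenyl)-1-hydroxyethylidene]-2,2-dimethyl-1,3-dioxane-4,6-dione F1. Methanolysis at reflux should give methyl 4-(3,5-dimethoxyphenyl)-3-oxobutanoate F2. Its sodium enolate (NaH, THF/DMF) forms at the doubly activated carbon and should be alkylated by 1-iodoicosane to methyl 2-[(3,5-dimethoxyphenyl)acetyl]docosanoate F3 (racemic). Krapcho dealkoxycarbonylation (LiCl, wet DMSO, 150 °C) should then give 9.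

Step 2. Redistribution among the H–B–Cl species and a second hydroboration may give dialkylchloroborane. The alkene may also isomerise or oligomerise under BCl3 before hydride transfer. Either would leave the identity and amount of the boron reagent uncertain. The fallback sets out from 4 and comes back at 5 through a bench-stable boron carrier. Iridium-catalysed hydroboration of 4 with pinacolborane ([Ir(cod)Cl]2, dppm, CH2Cl2, rt) should give 2-icosyl-4,4,5,5-tetramethyl-1,3,2-dioxaborolane F4. KHF2 in MeOH/H2O should convert it into potassium trifluoro(icosyl)borate F5, which can be recrystallised and weighed. Tetrachlorosilane in THF or MeCN should then release 5 just before step 3.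

Step 1. The arylacetyl chloride may lose HCl towards the aryl ketene and its dimers, or HCl may add to the diazo ketone where diazomethane runs short. The fallback sets out from 1 and comes back at 9 without any diazo compound. Chloride 2 with Me2CuLi (Et2O, −78 °C) should give 1-(3,5-dimethoxyphenyl)propan-2-one F6. KH followed by n-BuLi (THF, 0 °C) should deprotonate first the benzylic carbon and then the methyl group, giving the α,α'-dianion of F6 as its potassium lithium salt F7. 1-Bromoicosane should alkylate the more basic terminal carbanion (C3'), and quenching with NH4Cl should give 9.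

**Further compounds**

F1 | step 3 | 5-[2-(3,5-dimethoxyphenyl)-1-hydroxyethylidene]-2,2-dimethyl-1,3-dioxane-4,6-dione | COc1cc(CC(O)=C2C(=O)OC(C)(C)OC2=O)cc(OC)c1
F2 | step 3 | methyl 4-(3,5-dimethoxyphenyl)-3-oxobutanoate | COC(=O)CC(=O)Cc1cc(OC)cc(OC)c1
F3 | step 3 | methyl 2-[(3,5-dimethoxyphenyl)acetyl]docosanoate, racemic | CCCCCCCCCCCCCCCCCCCCC(C(=O)OC)C(=O)Cc1cc(OC)cc(OC)c1
F4 | step 2 | 2-icosyl-4,4,5,5-tetramethyl-1,3,2-dioxaborolane | CCCCCCCCCCCCCCCCCCCCB1OC(C)(C)C(C)(C)O1
F5 | step 2 | potassium trifluoro(icosyl)borate | CCCCCCCCCCCCCCCCCCCC[B-](F)(F)F.[K+]
F6 | step 1 | 1-(3,5-dimethoxyphenyl)propan-2-one | CC(=O)Cc1cc(OC)cc(OC)c1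
F7 | step 1 | potassium lithium salt of the α,α'-dianion of 1-(3,5-dimethoxyphenyl)propan-2-one, enolate geometry undefined | [K+].[Li+].[CH2-]C([O-])=Cc1cc(OC)cc(OC)c1
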